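## Retrosynthetic overview

1. The only ring, the butenolide, is formed last: I⁺-driven 5-exo-dig lactonisation of the acyclic (2E)-3-bromo-2-en-4-ynoic acid 10 through iodoalkyne 11 closes the ring and sets the (Z)-iodomethylidene.
2. Acid 10 comes from dienyne acetate 8, whose vinyl group is a masked CO2H (ozonolysis, then chlorite).
3. Acetate 8 comes from (R)-diynol 4 and vinylmagnesium chloride 5: hydroxyl-directed anti-carbomagnesiation, Br⁺ quench and in-flask acetylation fix the tetrasubstituted alkene geometry.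
4. Diynol 4 comes from diynone 3 by asymmetric transfer hydrogenation (sets the only stereocentre); 3 comes from bis(trimethylsilyl)butadiyne 1 and butanoyl chloride 2.

Assumption: the biogenesis of the ring is taken to be a haloperoxidase-type (X⁺) oxidative lactonisation of an acyclic 3-bromo-2-en-4-ynoic acid, with the carboxylate closing onto the halogenated alkyne.

## Route

Step 1
Reactants: 1 1,4-bis(trimethylsilyl)buta-1,3-diyne; 2 butanoyl chloride
Product: 3 1-(trimethylsilyl)octa-1,3-diyn-5-one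
Conditions: AlCl3 (1.1 equiv), CH2Cl2, 0 °C, 1 h; ice/aq HCl work-up
Reagents that add atoms: none
Why: Friedel–Crafts-type acyl-desilylation (ipso-acylation) of the bis-silyl diyne; the β-silyl-stabilised vinyl cation loses Me3Si⁺ and the electron-poor mono-acylated diynone does not react a second time; no stereocentre is formed.

Step 2
Reactants: 3 1-(trimethylsilyl)octa-1,3-diyn-5-one
Product: 4 (5R)-1-(trimethylsilyl)octa-1,3-diyn-5-ol
Conditions: Ru[(R,R)-TsDPEN](p-cymene) (preformed amido complex, 1 mol %), i-PrOH, 25 °C, no added base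
Reagents that add atoms: none
Why: Noyori asymmetric transfer hydrogenation of an α,β-acetylenic ketone; the (R,R)-catalyst delivers hydride to the face that gives the (R)-propargylic alcohol (the (S,S)-catalyst gives (S)-alkynols), and the base-free conditions leave both alkynes and the C–Si bond untouched.

Step 3
Reactants: 4 (5R)-1-(trimethylsilyl)octa-1,3-diyn-5-ol; 5 vinylmagnesium chloride
Product: 8 (3Z,5R)-3-bromo-4-ethenyl-1-(trimethylsilyl)oct-3-en-1-yn-5-yl acetate, via magnesium chelate 6 (not isolated), via bromo alkoxide 7 (not isolated)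
Conditions: 5 (4 equiv), THF/toluene, 70 °C, 6 h; −78 °C, BrCl2C–CCl2Br (3.5 equiv), to 0 °C; then Ac2O (5 equiv), DMAP (0.1 equiv), rt; aq NH4Cl
Reagents that add atoms: 1,2-dibromo-1,1,2,2-tetrachloroethane BrC(Cl)(Cl)C(Cl)(Cl)Br; acetic anhydride CC(=O)OC(C)=O
Why: Alkoxide-directed anti-carbomagnesiation of a propargylic alcohol (Fallis type): vinyl adds to the proximal alkyne carbon and Mg sits on the distal carbon in a five-membered O–Mg–C chelate, so brominolysis of the C–Mg bond with retention places Br cis to the carbinol carbon and the vinyl group cis to the silylethynyl group; the magnesium alkoxide is then O-acetylated in the same flask, and C-5 is not touched.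

Step 4
Reactants: 8 (3Z,5R)-3-bromo-4-ethenyl-1-(trimethylsilyl)oct-3-en-1-yn-5-yl acetate
Product: 10 (2E)-2-[(1R)-1-(acetyloxy)butyl]-3-bromo-5-(trimethylsilyl)pent-2-en-4-ynoic acid, via enal 9 (not isolated)
Conditions: O3, MeCN/H2O 9:1, 0 °C, to Sudan Red 7B end point; then NaClO2 (3 equiv), NaH2PO4, 0 °C to rt
Reagents that add atoms: ozone [O-][O+]=O; sodium chlorite [Na+].[O-]Cl=O
Why: Chemoselective ozonolysis of the unhindered terminal vinyl group (the tetrasubstituted bromo-enyne alkene and the silylalkyne are electron-poor and far slower) gives the enal directly in aqueous MeCN, and Pinnick (chlorite) oxidation in the same flask gives the acid; alkene geometry and the stereocentre are unchanged.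

Step 5
Reactants: 10 (2E)-2-[(1R)-1-(acetyloxy)butyl]-3-bromo-5-(trimethylsilyl)pent-2-en-4-ynoic acid
Product: 12 (1R)-1-[(5Z)-4-bromo-5-(iodomethylidene)-2-oxo-2,5-dihydrofuran-3-yl]butyl acetate, via iodoalkynoic acid 11 (not isolated)
Conditions: NIS (1.05 equiv), AgNO3 (15 mol %), DMF, 0 °C to rt, dark
Reagents that add atoms: N-iodosuccinimide O=C1CCC(=O)N1I
Why: Proposed new method: a one-flask oxidative iodolactonisation run through the iodoalkyne – Ag(I)/NIS turns the C–SiMe3 terminus into C–I (iodination of the silver acetylide), and Ag(I) π-activation of the iodoalkyne then triggers anti 5-exo-dig attack of the cis-carboxyl group at C-4 followed by protodeargentation with retention, so O and I end up cis ((Z)-iodomethylidene, also the thermodynamic isomer because the E isomer clashes with the C-4 bromine) and the remote stereocentre is untouched; the closest known reaction types are the Ag-catalysed NXS halogenation of silyl and terminal alkynes, the Ag-catalysed anti-addition of carboxylic acids to 1-haloalkynes giving (Z)-β-haloenol esters, and the metal-catalysed cyclisation of 5-halo-4-pentynoic acids to (Z)-halo enol lactones.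

## Compound list

1 | 1,4-bis(trimethylsilyl)buta-1,3-diyne | C[Si](C)(C)C#CC#C[Si](C)(C)C | starting material
2 | butanoyl chloride | CCCC(Cl)=O | starting material
3 | 1-(trimethylsilyl)octa-1,3-diyn-5-one | CCCC(=O)C#CC#C[Si](C)(C)C | intermediate
4 | (5R)-1-(trimethylsilyl)octa-1,3-diyn-5-ol | CCC[C@@H](O)C#CC#C[Si](C)(C)C | intermediate
5 | vinylmagnesium chloride (commercial THF solution) | C=C[Mg]Cl | starting material
6 | (5R)-4-ethenyl-5-propyl-3-[(trimethylsilyl)ethynyl]-2,5-dihydro-1,2-oxamagnesole (cyclic O–Mg–C chelate) | CCC[C@@H](O1)C(C=C)=C(C#C[Si](C)(C)C)[Mg]1 | intermediate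
7 | (3Z,5R)-3-bromo-4-ethenyl-1-(trimethylsilyl)oct-3-en-1-yn-5-ol (present as its magnesium alkoxide) | CCC[C@@H](O)/C(C=C)=C(\Br)C#C[Si](C)(C)C | intermediate
8 | (3Z,5R)-3-bromo-4-ethenyl-1-(trimethylsilyl)oct-3-en-1-yn-5-yl acetate | CCC[C@@H](OC(C)=O)/C(C=C)=C(\Br)C#C[Si](C)(C)C | intermediate
9 | (2E)-2-[(1R)-1-(acetyloxy)butyl]-3-bromo-5-(trimethylsilyl)pent-2-en-4-ynal | CCC[C@@H](OC(C)=O)/C(C=O)=C(\Br)C#C[Si](C)(C)C | intermediate
10 | (2E)-2-[(1R)-1-(acetyloxy)butyl]-3-bromo-5-(trimethylsilyl)pent-2-en-4-ynoic acid | CCC[C@@H](OC(C)=O)/C(C(=O)O)=C(\Br)C#C[Si](C)(C)C | intermediate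
11 | (2E)-2-[(1R)-1-(acetyloxy)butyl]-3-bromo-5-iodopent-2-en-4-ynoic acid | CCC[C@@H](OC(C)=O)/C(C(=O)O)=C(\Br)C#CI | intermediate
12 | (1R)-1-[(5Z)-4-bromo-5-(iodomethylidene)-2-oxo-2,5-dihydrofuran-3-yl]butyl acetate | CCC[C@@H](OC(C)=O)C1=C(Br)/C(=C/I)OC1=O | target

## Step count and risks

Total step count: 5. Longest linear sequence: 5 steps (1 → 3 → 4 → 8 → 10 → 12).

The three steps most likely to fail are steps 3, 4 and 5.

**Step 3** (regiocontrol of the carbomagnesiation on a conjugated diynol; possible attack on the distal alkyne). The fallback sets out from 1 and comes back to the route at 10. It builds the same tetrasubstituted alkene by a titanium-mediated alkynoate–aldehyde coupling instead of a directed Grignard addition.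
- Mono-desilylative lithiation of 1 (MeLi·LiBr, THF) gives lithium 4-(trimethylsilyl)buta-1,3-diyn-1-ide F1, trapped with Boc2O as tert-butyl 5-(trimethylsilyl)penta-2,4-diynoate F2.
- Ti(O-i-Pr)4/2 i-PrMgCl (−78 to −50 °C) forms the ester-chelated diisopropoxytitanacyclopropene of F2 F3. This inserts butanal at the ester-bearing carbon to give the 2,2-diisopropoxy-1-oxa-2-titanacyclopent-3-ene F4, with C–C and C–Ti formed syn.
- NBS cleaves the C–Ti bond with retention to give racemic tert-butyl (2E)-3-bromo-2-(1-hydroxybutyl)-5-(trimethylsilyl)pent-2-en-4-ynoate F5.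
- Lipase PS with vinyl acetate acetylates only the (R)-alcohol (Kazlauskas rule; maximum 50 % yield), giving tert-butyl (2E)-2-[(1R)-1-(acetyloxy)butyl]-3-bromo-5-(trimethylsilyl)pent-2-en-4-ynoate F6, which is separated from the (S)-alcohol.
- TFA in CH2Cl2 removes the tert-butyl group to give 10.

**Step 4** (ozone could also attack the bromo-enyne alkene of the cross-conjugated diene). The fallback sets out from 8 and comes back at 9, then 10. It replaces ozone by a sterically controlled two-stage glycol cleavage.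
- Catalytic OsO4/NMO dihydroxylates only the monosubstituted vinyl group to give (3Z,5R)-3-bromo-4-(1,2-dihydroxyethyl)-1-(trimethylsilyl)oct-3-en-1-yn-5-yl acetate F7.
- NaIO4 cleaves the diol to enal 9, which is oxidised with NaClO2/NaH2PO4/2-methyl-2-butene to 10.

**Step 5** (competing protodesilylation and cyclisation to the halogen-free lactone, over-iodination, or E/Z leakage). The fallback sets out from 10 and comes back at 12. It separates ring closure from iodination.
- Buffered fluoride (TBAF/AcOH, THF, 0 °C) gives (2E)-2-[(1R)-1-(acetyloxy)butyl]-3-bromopent-2-en-4-ynoic acid F8.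
- Ag2CO3 (10 mol %) cyclises it 5-exo-dig to (1R)-1-(4-bromo-5-methylidene-2-oxo-2,5-dihydrofuran-3-yl)butyl acetate F9.
- ICl (CH2Cl2, −78 °C) adds across the exocyclic enol-ester double bond to give (1R)-1-[4-bromo-5-chloro-5-(iodomethyl)-2-oxo-2,5-dihydrofuran-3-yl]butyl acetate F10.
- Et3N eliminates HCl to the thermodynamically preferred (Z)-iodomethylidene compound 12.

Further compounds

F1 | step 3 | lithium 4-(trimethylsilyl)buta-1,3-diyn-1-ide | [Li]C#CC#C[Si](C)(C)C
F2 | step 3 | tert-butyl 5-(trimethylsilyl)penta-2,4-diynoate | CC(C)(C)OC(=O)C#CC#C[Si](C)(C)C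
F3 | step 3 | diisopropoxytitanacyclopropene of F2 (Ti across C2≡C3) | CC(C)O[Ti]1(OC(C)C)C(C(=O)OC(C)(C)C)=C1C#C[Si](C)(C)C
F4 | step 3 | tert-butyl 2,2-diisopropoxy-5-propyl-3-[(trimethylsilyl)ethynyl]-1-oxa-2-titanacyclopent-3-ene-4-carboxylate (racemic) | CCCC1O[Ti](OC(C)C)(OC(C)C)C(C#C[Si](C)(C)C)=C1C(=O)OC(C)(C)C
F5 | step 3 | racemic tert-butyl (2E)-3-bromo-2-(1-hydroxybutyl)-5-(trimethylsilyl)pent-2-en-4-ynoate | CCCC(O)/C(C(=O)OC(C)(C)C)=C(\Br)C#C[Si](C)(C)C
F6 | step 3 | tert-butyl (2E)-2-[(1R)-1-(acetyloxy)butyl]-3-bromo-5-(trimethylsilyl)pent-2-en-4-ynoate | CCC[C@@H](OC(C)=O)/C(C(=O)OC(C)(C)C)=C(\Br)C#C[Si](C)(C)C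
F7 | step 4 | (3Z,5R)-3-bromo-4-(1,2-dihydroxyethyl)-1-(trimethylsilyl)oct-3-en-1-yn-5-yl acetate (epimers at the new carbinol) | CCC[C@@H](OC(C)=O)/C(C(O)CO)=C(\Br)C#C[Si](C)(C)C
F8 | step 5 | (2E)-2-[(1R)-1-(acetyloxy)butyl]-3-bromopent-2-en-4-ynoic acid | CCC[C@@H](OC(C)=O)/C(C(=O)O)=C(\Br)C#C
F9 | step 5 | (1R)-1-(4-bromo-5-methylidene-2-oxo-2,5-dihydrofuran-3-yl)butyl acetate | CCC[C@@H](OC(C)=O)C1=C(Br)C(=C)OC1=O
F10 | step 5 | (1R)-1-[4-bromo-5-chloro-5-(iodomethyl)-2-oxo-2,5-dihydrofuran-3-yl]butyl acetate (epimers at C-5) | CCC[C@@H](OC(C)=O)C1=C(Br)C(Cl)(CI)OC1=O
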